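Retrosynthetic overview (benzofuran numbering)
1. Feature: ring B is O1–C2–C3–C3a–C7a. O1, C7a, C3a and C3 form the s-cis heterodiene of a ring A ketone (C7a=O) with an exocyclic ethylidene group on C3a. C2 is a single benzylidene carbon carrying the trimethoxyphenyl ring.
2. Key disconnection: O1–C2 and C2–C3 are cut together, giving enone 18 and a chiral sulfonium benzylide released from tosylhydrazone 21 (formal [4+1]). This sets C2 and C3.
3. After it: hexahydrobenzofuran 26 is raised to the 2,4-dienone by freeing and oxidising the C6 oxygen and removing one hydrogen each from C4 and C7.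
4. Before it: C5 is set first, by decarboxylative asymmetric allylation of the enol carbonate of 3-ethoxy-6-methoxycyclohexenone. Carbonyl transposition, β-borylation/oxidation, silylation and an aldol condensation with acetaldehyde then give 18.
5. Ring order: ring A and the arene are purchased; ring B is the only ring closed (step 11).

Key step: step 11

Assumption 1: in step 4 the methoxy group is taken to sit where the alkyl group of a 2-alkylcyclohexanone enol carbonate sits, so the (S)-ligand should give (R)-8; if the sense is reversed, the (R)-ligand is used.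
Assumption 2: the sense of step 11 follows from the usual model of bicyclic sulfonium benzylides (aryl syn to the sulfur lone pair, attack on the face away from the gem-dimethyl group), which assigns 2S to sulfide 22; if the sense is reversed, the (1S,4S,5S) sulfide is used.
Remark: the C6 carbinol centre made in step 6 is destroyed in step 13, so either epimer serves.

Step 1
Reactants: 1 3-ethoxycyclohex-2-en-1-one
Product: 3 (±)-3-ethoxy-6-hydroxycyclohex-2-en-1-one, via sodium dienolate 2 (not isolated)
Conditions: NaN(SiMe3)2, THF, −78 °C; 2-(phenylsulfonyl)-3-phenyloxaziridine, −78 °C; AcOH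
Reagents that add atoms: 2-(phenylsulfonyl)-3-phenyloxaziridine, O=S(=O)(c1ccccc1)N1OC1c1ccccc1
Why: Kinetic deprotonation of a vinylogous ester takes the α′ proton, and oxygen transfer from the N-sulfonyloxaziridine to that enolate (Davis oxidation) gives the acyloin, whose racemic centre is flattened again in step 3.

Step 2
Reactants: 3 (±)-3-ethoxy-6-hydroxycyclohex-2-en-1-one
Product: 4 (±)-3-ethoxy-6-methoxycyclohex-2-en-1-one
Conditions: MeI, Ag2O, 4 Å molecular sieves, CH2Cl2, rt, dark
Reagents that add atoms: iodomethane, CI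
Why: The Purdie methylation etherifies the secondary hydroxyl without a strong base, so the acyloin neither tautomerises nor condenses, and the vinylogous ester oxygen is not alkylated.

Step 3
Reactants: 4 (±)-3-ethoxy-6-methoxycyclohex-2-en-1-one; 5 allyl chloroformate
Product: 7 allyl 5-ethoxy-2-methoxycyclohexa-1,5-dien-1-yl carbonate, via lithium dienolate 6 (not isolated)
Conditions: LiN(SiMe3)2, TMEDA, THF, −78 °C; 5, −78 → 0 °C
Reagents that add atoms: allyl chloroformate, C=CCOC(Cl)=O
Why: O-acylation of the fully substituted α′ enolate by a chloroformate gives the allyl enol carbonate, and any C-acylated β-keto ester would feed the same palladium enolate in step 4.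

Step 4
Reactants: 7 allyl 5-ethoxy-2-methoxycyclohexa-1,5-dien-1-yl carbonate
Product: 8 (R)-6-allyl-3-ethoxy-6-methoxycyclohex-2-en-1-one
Conditions: Pd2(dba)3 (2.5 mol %), (S)-4-tert-butyl-2-[2-(diphenylphosphino)phenyl]-4,5-dihydrooxazole (6.25 mol %), toluene, 25 °C
Reagents that add atoms: none
Why: In this decarboxylative asymmetric allylic alkylation (Tsuji–Trost type), ionisation and loss of CO2 give a chiral phosphinooxazoline–palladium allyl enolate that can only bond at the α′ carbon, and the ligand chooses the enolate face and so sets the future C5.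

Step 5
Reactants: 8 (R)-6-allyl-3-ethoxy-6-methoxycyclohex-2-en-1-one
Product: 10 (R)-4-allyl-4-methoxycyclohex-2-en-1-one, via ethoxy allylic alcohol 9 (not isolated)
Conditions: LiAlH4, Et2O, 0 °C; then 1 M aq HCl, 0 °C → rt
Reagents that add atoms: water, O
Why: In this Stork–Danheiser transposition, 1,2-reduction followed by acid hydrolysis of the enol ether with loss of the allylic hydroxyl moves the carbonyl to the future C7a and leaves the quaternary centre untouched.

Step 6
Reactants: 10 (R)-4-allyl-4-methoxycyclohex-2-en-1-one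
Product: 12 (3S,4R)-4-allyl-3-hydroxy-4-methoxycyclohexan-1-one, via β-boryl ketone 11 (not isolated)
Conditions: B2pin2 (1.1 equiv), CuCl (5 mol %), bis[2-(diphenylphosphino)phenyl] ether (5 mol %), NaOt-Bu (10 mol %), MeOH (2 equiv), THF, rt; then NaBO3·4H2O, THF–H2O, rt
Reagents that add atoms: sodium perborate, [Na+].[O-]OB=O (oxygen of 12); bis(pinacolato)diboron, CC1(C)OB(OC1(C)C)B1OC(C)(C)C(C)(C)O1 (boryl group of 11 only)
Why: Copper-catalysed conjugate borylation takes the enone far faster than the isolated allyl C=C and delivers boron anti to the pseudoaxial methoxy group, and the perborate oxidation proceeds with retention and is mild enough to keep the β-hydroxy ketone.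

Step 7
Reactants: 12 (3S,4R)-4-allyl-3-hydroxy-4-methoxycyclohexan-1-one
Product: 13 (3S,4R)-4-allyl-3-(tert-butyldimethylsilyloxy)-4-methoxycyclohexan-1-one
Conditions: t-BuMe2SiOTf, 2,6-lutidine, CH2Cl2, −78 → 0 °C
Reagents that add atoms: tert-butyldimethylsilyl triflate, CC(C)(C)[Si](C)(C)OS(=O)(=O)C(F)(F)F
Why: Silyl triflate with a hindered pyridine silylates the crowded carbinol at low temperature without enolising the ketone or causing β-elimination.

Step 8
Reactants: 13 (3S,4R)-4-allyl-3-(tert-butyldimethylsilyloxy)-4-methoxycyclohexan-1-one; 14 acetaldehyde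
Product: 16 (4S,5S)-4-allyl-5-(tert-butyldimethylsilyloxy)-2-(1-hydroxyethyl)-4-methoxycyclohexan-1-one (epimers at C2 and at the carbinol carbon), via kinetic lithium enolate 15 (not isolated)
Conditions: LiN(i-Pr)2, THF, −78 °C; 14 (excess, freshly distilled), −78 °C; AcOH
Reagents that add atoms: acetaldehyde, CC=O
Why: In this directed aldol addition the bulky amide base removes a proton from the methylene remote from the silyloxy-bearing carbon, which also avoids β-elimination, and the two new centres are removed in step 9.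

Step 9
Reactants: 16 (4S,5S)-4-allyl-5-(tert-butyldimethylsilyloxy)-2-(1-hydroxyethyl)-4-methoxycyclohexan-1-one
Product: 18 (4S,5S)-4-allyl-5-(tert-butyldimethylsilyloxy)-2-[(E)-ethylidene]-4-methoxycyclohexan-1-one, via aldol mesylate 17 (not isolated)
Conditions: MsCl, Et3N, CH2Cl2, 0 °C; then DBU, 0 °C, short contact
Reagents that add atoms: methanesulfonyl chloride, CS(=O)(=O)Cl (in 17 only)
Why: In this mesylation and E1cB elimination the mesylate leaves far more readily than the ring silyloxide, the more stable E isomer (methyl away from the carbonyl) results, and the brief cold base contact keeps the double bond exocyclic.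

Step 10
Reactants: 19 3,4,5-trimethoxybenzaldehyde; 20 p-toluenesulfonyl hydrazide
Product: 21 (E)-3,4,5-trimethoxybenzaldehyde N-tosylhydrazone
Conditions: MeOH, rt, filtration
Reagents that add atoms: p-toluenesulfonyl hydrazide, Cc1ccc(cc1)S(=O)(=O)NN
Why: Hydrazone condensation of an aromatic aldehyde is fast and the E product crystallises from methanol.

Step 11
Reactants: 18 (4S,5S)-4-allyl-5-(tert-butyldimethylsilyloxy)-2-[(E)-ethylidene]-4-methoxycyclohexan-1-one; 21 (E)-3,4,5-trimethoxybenzaldehyde N-tosylhydrazone; 22 (1R,4R,5R)-4,7,7-trimethyl-6-thiabicyclo[3.2.1]octane (isothiocineole)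
Product: 26 (2S,3S,5S,6S)-5-allyl-6-(tert-butyldimethylsilyloxy)-5-methoxy-3-methyl-2-(3,4,5-trimethoxyphenyl)-2,3,4,5,6,7-hexahydrobenzofuran, via hydrazone sodium salt 23 (not isolated), via aryldiazomethane 24 (not isolated), via sulfonium benzylide 25 (not isolated)
Conditions: 21 (1.5 equiv), NaOMe (1.5 equiv), MeOH, rt, evaporate to dryness; then 18, 22 (1.0 equiv), Rh2(OAc)4 (1 mol %), BnEt3NCl (10 mol %), 1,4-dioxane, 40 °C; chromatography on Et3N-washed silica
Reagents that add atoms: tosylhydrazone 21 (delivers the C2 benzylidene unit), COc1cc(/C=N/NS(=O)(=O)c2ccc(C)cc2)cc(OC)c1OC; sodium methoxide, [Na+].[O-]C (sodium of 23 only); sulfide 22, C[C@@H]1CC[C@@H]2C[C@H]1SC2(C)C (in 25 only)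
Why: Proposed new method: salt 23 fragments (Bamford–Stevens) to diazoalkane 24, Rh2(OAc)4 passes its carbene to sulfide 22, ylide 25 adds through C2 to C3 of the enone, and the C7a enolate oxygen expels the sulfide from C2, so that C2–C3 and O1–C2 form and ring B closes in the 5-exo-tet mode while 22 is returned. The closest known reactions are the formal [4+1] annulations of sulfonium ylides with 2-ylidene-1,3-dicarbonyl compounds and ortho-quinone methides and the carbene-transfer cyclopropanation of simple enones by the same benzylides; closure through oxygen on a singly activated 2-alkylidenecyclohexanone has not been shown. Oxygen should win over C3a because the ring holds O and C3 cis on the enolate double bond, because carbon closure would have to build a spiro quaternary centre flanked by two substituted carbons, and because the electron-rich aryl group loosens the C2–S bond and so favours the harder terminus. C2 is controlled by the sulfide, whose ylide reacts from one conformer on the face turned away from the gem-dimethyl group, and inversion in the displacement then gives 2S. C3 is fixed in the addition, which must take the enone face opposite to the C5 methoxy group, and trans follows because only the betaine rotamer that keeps aryl and methyl apart can align O, C2 and S for backside attack. The step also needs 1,4- over 1,2-addition (semi-stabilised ylide, hindered ketone), capture of the rhodium carbene by sulfur instead of the allyl C=C (a full equivalent of 22, slow release of 24) and reagent over substrate control, which is helped by the chair with axial OMe and OSi groups that screens the unwanted face and keeps the allyl group equatorial.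

Step 12
Reactants: 26 (2S,3S,5S,6S)-5-allyl-6-(tert-butyldimethylsilyloxy)-5-methoxy-3-methyl-2-(3,4,5-trimethoxyphenyl)-2,3,4,5,6,7-hexahydrobenzofuran
Product: 27 (2S,3S,5S,6S)-5-allyl-5-methoxy-3-methyl-2-(3,4,5-trimethoxyphenyl)-2,3,4,5,6,7-hexahydrobenzofuran-6-ol
Conditions: n-Bu4NF, THF, 0 °C → rt
Reagents that add atoms: none
Why: Fluoride desilylation is non-acidic, so the tetrasubstituted enol ether of ring B, the tertiary methyl ether and the allyl group are left alone.

Step 13
Reactants: 27 (2S,3S,5S,6S)-5-allyl-5-methoxy-3-methyl-2-(3,4,5-trimethoxyphenyl)-2,3,4,5,6,7-hexahydrobenzofuran-6-ol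
Product: 28 (2S,3S,5S)-5-allyl-5-methoxy-3-methyl-2-(3,4,5-trimethoxyphenyl)-3,4,5,7-tetrahydrobenzofuran-6(2H)-one
Conditions: (n-Pr)4N[RuO4] (5 mol %), N-methylmorpholine N-oxide, 4 Å molecular sieves, CH2Cl2, rt
Reagents that add atoms: none
Why: The Ley–Griffith oxidation turns the hindered secondary alcohol into the C6 ketone under neutral conditions that tolerate the enol ether and the alkene, and it erases the auxiliary C6 centre.

Step 14
Reactants: 28 (2S,3S,5S)-5-allyl-5-methoxy-3-methyl-2-(3,4,5-trimethoxyphenyl)-3,4,5,7-tetrahydrobenzofuran-6(2H)-one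
Product: 29 (2S,3S,5S)-5-allyl-5-methoxy-3-methyl-2-(3,4,5-trimethoxyphenyl)-3,5-dihydrobenzofuran-6(2H)-one (target)
Conditions: DDQ (1.05 equiv), 1,4-dioxane, rt, dark
Reagents that add atoms: none
Why: DDQ takes hydride from the axial C4–H allylic to the electron-rich C3a=C7a enol ether and the oxocarbenium ion loses the doubly activated C7 proton, which is the γ,δ-dehydrogenation that converts steroidal 3,5-dienol ethers into 4,6-dien-3-ones; C5 is quaternary, C2 and C3 are not involved, and room temperature keeps the allyl dienone below the onset of sigmatropic shifts.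

Compound list
1 | 3-ethoxycyclohex-2-en-1-one | CCOC1=CC(=O)CCC1 | starting material
2 | sodium 5-ethoxycyclohexa-1,5-dien-1-olate | CCOC1=CC([O-])=CCC1.[Na+] | intermediate
3 | (±)-3-ethoxy-6-hydroxycyclohex-2-en-1-one | CCOC1=CC(=O)C(O)CC1 | intermediate
4 | (±)-3-ethoxy-6-methoxycyclohex-2-en-1-one | CCOC1=CC(=O)C(OC)CC1 | intermediate
5 | allyl chloroformate | C=CCOC(Cl)=O | starting material
6 | lithium 5-ethoxy-2-methoxycyclohexa-1,5-dien-1-olate | CCOC1=CC([O-])=C(OC)CC1.[Li+] | intermediate
7 | allyl 5-ethoxy-2-methoxycyclohexa-1,5-dien-1-yl carbonate | C=CCOC(=O)OC1=C(OC)CCC(OCC)=C1 | intermediate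
8 | (R)-6-allyl-3-ethoxy-6-methoxycyclohex-2-en-1-one | C=CC[C@]1(OC)CCC(OCC)=CC1=O | intermediate
9 | (6R)-6-allyl-3-ethoxy-6-methoxycyclohex-2-en-1-ol (C1 epimers) | C=CC[C@]1(OC)CCC(OCC)=CC1O | intermediate
10 | (R)-4-allyl-4-methoxycyclohex-2-en-1-one | C=CC[C@]1(OC)CCC(=O)C=C1 | intermediate
11 | (3S,4R)-4-allyl-4-methoxy-3-(4,4,5,5-tetramethyl-1,3,2-dioxaborolan-2-yl)cyclohexan-1-one | C=CC[C@]1(OC)CCC(=O)C[C@@H]1B2OC(C)(C)C(C)(C)O2 | intermediate
12 | (3S,4R)-4-allyl-3-hydroxy-4-methoxycyclohexan-1-one | C=CC[C@]1(OC)CCC(=O)C[C@@H]1O | intermediate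
13 | (3S,4R)-4-allyl-3-(tert-butyldimethylsilyloxy)-4-methoxycyclohexan-1-one | C=CC[C@]1(OC)CCC(=O)C[C@@H]1O[Si](C)(C)C(C)(C)C | intermediate
14 | acetaldehyde | CC=O | starting material
15 | lithium (4S,5S)-4-allyl-5-(tert-butyldimethylsilyloxy)-4-methoxycyclohex-1-en-1-olate | C=CC[C@]1(OC)CC=C([O-])C[C@@H]1O[Si](C)(C)C(C)(C)C.[Li+] | intermediate
16 | (4S,5S)-4-allyl-5-(tert-butyldimethylsilyloxy)-2-(1-hydroxyethyl)-4-methoxycyclohexan-1-one (epimers at C2 and carbinol carbon) | C=CC[C@]1(OC)CC(C(C)O)C(=O)C[C@@H]1O[Si](C)(C)C(C)(C)C | intermediate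
17 | methanesulfonate of 16 | C=CC[C@]1(OC)CC(C(C)OS(C)(=O)=O)C(=O)C[C@@H]1O[Si](C)(C)C(C)(C)C | intermediate
18 | (4S,5S)-4-allyl-5-(tert-butyldimethylsilyloxy)-2-[(E)-ethylidene]-4-methoxycyclohexan-1-one | C=CC[C@]1(OC)C/C(=C\C)C(=O)C[C@@H]1O[Si](C)(C)C(C)(C)C | intermediate
19 | 3,4,5-trimethoxybenzaldehyde | COc1cc(C=O)cc(OC)c1OC | starting material
20 | p-toluenesulfonyl hydrazide | Cc1ccc(cc1)S(=O)(=O)NN | starting material
21 | (E)-3,4,5-trimethoxybenzaldehyde N-tosylhydrazone | COc1cc(/C=N/NS(=O)(=O)c2ccc(C)cc2)cc(OC)c1OC | intermediate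
22 | (1R,4R,5R)-4,7,7-trimethyl-6-thiabicyclo[3.2.1]octane (isothiocineole, recovered) | C[C@@H]1CC[C@@H]2C[C@H]1SC2(C)C | starting material
23 | sodium salt of 21 | COc1cc(/C=N/[N-]S(=O)(=O)c2ccc(C)cc2)cc(OC)c1OC.[Na+] | intermediate
24 | 5-(diazomethyl)-1,2,3-trimethoxybenzene | COc1cc(C=[N+]=[N-])cc(OC)c1OC | intermediate
25 | 3,4,5-trimethoxybenzylide of 22 (ylide carbon on the sulfur lone pair syn to the C8 bridge) | C[C@@H]1CC[C@@H]2C[C@H]1[S@@+]([CH-]c3cc(OC)c(OC)c(OC)c3)C2(C)C | intermediate
26 | (2S,3S,5S,6S)-5-allyl-6-(tert-butyldimethylsilyloxy)-5-methoxy-3-methyl-2-(3,4,5-trimethoxyphenyl)-2,3,4,5,6,7-hexahydrobenzofuran | C=CC[C@]1(OC)CC2=C(C[C@@H]1O[Si](C)(C)C(C)(C)C)O[C@H](c1cc(OC)c(OC)c(OC)c1)[C@H]2C | intermediate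
27 | (2S,3S,5S,6S)-5-allyl-5-methoxy-3-methyl-2-(3,4,5-trimethoxyphenyl)-2,3,4,5,6,7-hexahydrobenzofuran-6-ol | C=CC[C@]1(OC)CC2=C(C[C@@H]1O)O[C@H](c1cc(OC)c(OC)c(OC)c1)[C@H]2C | intermediate
28 | (2S,3S,5S)-5-allyl-5-methoxy-3-methyl-2-(3,4,5-trimethoxyphenyl)-3,4,5,7-tetrahydrobenzofuran-6(2H)-one | C=CC[C@]1(OC)CC2=C(CC1=O)O[C@H](c1cc(OC)c(OC)c(OC)c1)[C@H]2C | intermediate
29 | (2S,3S,5S)-5-allyl-5-methoxy-3-methyl-2-(3,4,5-trimethoxyphenyl)-3,5-dihydrobenzofuran-6(2H)-one | C=CC[C@]1(OC)C=C2C(=CC1=O)O[C@H](c1cc(OC)c(OC)c(OC)c1)[C@H]2C | target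

Total step count: 14. Longest linear sequence: 13 (steps 1–9 and 11–14); step 10 is the side branch.

Steps most likely to fail

1. Step 11.
- Risk: the betaine may close through carbon instead of oxygen, or the ylide may discriminate poorly between the two faces of the ethylidene group.
- Fallback (known chemistry, from 18 back to 26): the reaction is run for the outcome that sulfonium benzylides are known to give with enones. Ylide 25, generated as in step 11, cyclopropanates 18 to the spirocyclopropyl ketone F1, with aryl trans to methyl and methyl anti to the carbonyl, and F1 is isolated.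
- A Cloke–Wilson rearrangement (Sc(OTf)3 5 mol %, CH2Cl2, 0 °C) then breaks the donor–acceptor bond C2–C3a and recloses through the ketone oxygen. C3 is not touched and C2 should settle trans to it, which gives 26.

2. Step 14.
- Risk: hydride may be lost from the tertiary allylic C3–H instead of C4–H, which would drain material toward a furan. Further oxidation at the benzylic C2–H, or acid-induced allyl migration with aromatisation, are also possible.
- Fallback (from 28 to 29): LiN(SiMe3)2 and Me3SiCl (THF, −78 °C) give the 6-trimethylsilyloxy diene F2.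
- NBS (THF, −78 °C) brominates its most nucleophilic terminus, C3a, from the face opposite to the C3 methyl and C5 allyl groups, giving the 3a-bromo enone F3.
- DBU (0 °C) removes HBr by anti elimination. Bromine is syn to C3–H, so only C4 offers an antiperiplanar hydrogen, and the C3a=C4 bond of 29 should form regiospecifically.

3. Step 4.
- Risk: the α-methoxy enolate may be allylated with weak facial discrimination, or may be protonated instead.
- A small share of the C5 antipode is tolerable, because the reagent-controlled step 11 turns it into a separable diastereomer.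
- Fallback (from 1 back to 8) forms the C–O bond, not the C–C bond, enantioselectively. LiN(i-Pr)2 and allyl bromide give racemic 6-allyl-3-ethoxycyclohex-2-en-1-one F4.
- Its potassium enolate (KN(SiMe3)2, THF, −78 °C) is hydroxylated with an enantiopure (camphorsulfonyl)oxaziridine (reagent-controlled Davis oxidation) to the tertiary acyloin (R)-6-allyl-3-ethoxy-6-hydroxycyclohex-2-en-1-one F5. NaH and MeI (THF, 0 °C) then give 8.

Further compounds
F1 | step 11 | (1S,2R,3S,6S,7S)-7-allyl-6-(tert-butyldimethylsilyloxy)-7-methoxy-2-methyl-1-(3,4,5-trimethoxyphenyl)spiro[2.5]octan-4-one | C=CC[C@]1(OC)C[C@@]2([C@H](C)[C@H]2c3cc(OC)c(OC)c(OC)c3)C(=O)C[C@@H]1O[Si](C)(C)C(C)(C)C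
F2 | step 14 | (2S,3S,5S)-5-allyl-5-methoxy-3-methyl-2-(3,4,5-trimethoxyphenyl)-6-(trimethylsilyloxy)-2,3,4,5-tetrahydrobenzofuran | C=CC[C@]1(OC)CC2=C(C=C1O[Si](C)(C)C)O[C@H](c3cc(OC)c(OC)c(OC)c3)[C@H]2C
F3 | step 14 | (2S,3R,3aS,5S)-5-allyl-3a-bromo-5-methoxy-3-methyl-2-(3,4,5-trimethoxyphenyl)-3,3a,4,5-tetrahydrobenzofuran-6(2H)-one | C=CC[C@]1(OC)C[C@@]2(Br)C(=CC1=O)O[C@H](c3cc(OC)c(OC)c(OC)c3)[C@H]2C
F4 | step 4 | (±)-6-allyl-3-ethoxycyclohex-2-en-1-one | C=CCC1CCC(OCC)=CC1=O
F5 | step 4 | (R)-6-allyl-3-ethoxy-6-hydroxycyclohex-2-en-1-one | C=CC[C@]1(O)CCC(OCC)=CC1=O
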